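The data were generated by integration for substances that don't exist; noise was put on by code.

**The clock.** The flasks are read at 2.0 min, and what counts is how long that is in a flask's own time. Take the fraction of starting complex left, invert it, subtract one, and divide by c(starting complex) times time. Saturday's value over Friday's, each at its last reading, is 0.967, so the loss looks second-order, and you can freeze that constant.

| flask | starting complex | incoming ligand | remark | time |
|---|---|---|---|---|
| Saturday's | 0.67 M | 0.80 equiv | run made earlier |  |
| Friday's | 2 M | 0.80 equiv | run made earlier |  |
| noon | 1.0 M | 0.800 equiv |  | 2.0 min |
| winter | 1.0 M | 1.20 equiv |  | 2.0 min |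
| dusk | 1.0 M | 2.50 equiv |  | 2.0 min |

- Saturday's (time / s: complex with two exchanged / %, complex with one exchanged / %, starting complex / %): 10.0: 0.3, 8.8, 70.2; 15.0: 0.2, 11.4, 61.1; 25.0: 0.8, 14.7, 48.4
- Friday's (time / s: complex with two exchanged / %, complex with one exchanged / %, starting complex / %): 10.0: 1.5, 15.1, 43.4; 15.0: 2.5, 16.6, 33.7; 20.0: 3.1, 15.8, 27.9; 25.0: 3.4, 16.2, 23.3

(scatter of a reading: 0.3 percentage points)

- the analysis behind the earlier runs scatters by 0.3 percentage points, standard deviation

1. final complex with two exchanged, as a percentage of the starting complex charged, for each flask in turn (noon, winter, dusk)

**One number.** Multiply the frozen constant by c(starting complex) and the time of reading. This gives θ, a Damköhler number, which counts how many times the clock has passed the time in which starting complex falls to half: 7.90 for noon. The fraction left is then the inverse of one plus θ, which is 11.2%.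

**Reading it.** My reckoning is this: Friday's last reading stood at θ = 3.29 with 3.4% complex with two exchanged. Noon has the same ratio and a larger θ, so I expect noon to read above that. But noon, winter and dusk share c(starting complex) and the time of reading, so this reckoning gives them one θ, and its constant was read at 0.80 equiv, so it is silent on what more incoming ligand does. One number is not enough here.

**The forecast.** It gives 4.5%, 13% and 38%, holding that “More ligand should favour exchange over the hidden path and drive the second step”.

    starting complex + incoming ligand ⇌ leaving ligand + complex with one exchanged (K = 0.930, k = 0.0230 M⁻¹ s⁻¹)
    complex with one exchanged + incoming ligand ⇌ leaving ligand + complex with two exchanged (K = 1.20, k = 0.0110 M⁻¹ s⁻¹)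
    complex with one exchanged + incoming ligand → over-reaction product (k = 0.0200 M⁻¹ s⁻¹)
    2 starting complex → self-condensation product (k = 0.0210 M⁻¹ s⁻¹)

**What stands.** The flasks give 6.10%, 9.13% and 14.6%; noon stands above Friday's last reading, and dusk stands below the forecast. Against the 11.2% reckoned from θ = 7.90, noon keeps 13% of its starting complex and winter 11%, but dusk keeps less, 4.4%. In winter, taking each step alone at the charged concentrations, complex with one exchanged has a half-life of 0.48 min towards over-reaction product, shorter than the 0.88 min towards complex with two exchanged, which counts the forward rate and leaves out the way back. At 2.00 min winter holds 22.3% over-reaction product beside 9.13% complex with two exchanged.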